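**Plan**

1. Numbering (daucane): C1 = quaternary ring-fusion carbon with CH3; C2, C3 = cyclopentane CH2; C4 = carbinol carbon with isopropyl; C5 = ring-fusion CH; C6 = ester carbon; C7 = ketone; C8 = C(OH)CH3; C9 = CHOH; C10 = CH2.
2. Retrosynthetic cuts: aryl ester and benzyl ether; the C8/C9 diol (from a C8=C9 enone); C6–O (enolate hydroxylation); C9=C10 (metathesis, seven-membered ring); C4–isopropyl; C3–C4 (ring closure of the cyclopentane); C5–C1 (Claisen rearrangement).
3. Forward order: a γ-lactone (carbonyl = future C4, ring oxygen on future C7) is joined at C5 to the quaternary carbon C1 by a Johnson–Claisen rearrangement. Its iodoethyl arm then attacks the lactone carbonyl, closing the cyclopentanone and opening the lactone. Isopropyl addition, metathesis to the seven-membered ring and oxidation-state adjustments follow.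
4. Enabling feature: the lactone carbonyl C4 lies five atoms from the C3–iodine carbon (C3–C2–C1–C5–C4) with quaternary C1 in the tether, and the lactone ring oxygen is a tethered leaving group. A 5-exo attack therefore gives a stable hemiketalate, and the temporary lactone ring that steered the Claisen step is removed in the same event.
5. Stereochemistry: C7 (catalytic asymmetric crotylboration) controls C5 (Claisen anti to the C7 substituent on the lactone ring), which controls C1 (chair transition state, Z-alkene). C4 then follows from addition anti to the C5 side chain and C1 methyl, C6 from enolate oxidation anti to C4, and C8/C9 from dihydroxylation anti to the axial C1 methyl. The controller centres C7 and C8 are erased on the way to the enone.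

Key step: step 7

Remark: in step 1 the (S)-configured phosphoric acid is assumed, from the accepted chair model, to give the (4R)-carbinol; if the sense proves opposite, the (R)-catalyst is used with no other change.

**Step 1**
Reactants: 1 methyl 4-oxobutanoate; 2 (E)-crotylboronic acid pinacol ester
Product: 4 (5R)-5-[(2S)-but-3-en-2-yl]oxolan-2-one, via hydroxy ester 3 (not isolated)
Conditions: (S)-3,3′-bis(2,4,6-triisopropylphenyl)-1,1′-binaphthyl-2,2′-diyl hydrogen phosphate (5 mol %), toluene, −30 °C; then p-TsOH·H2O (5 mol %), toluene, rt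
Reagents that add atoms: none
Why: Brønsted-acid-catalysed asymmetric crotylboration through a closed chair transition state should set the carbinol centre (future C7) by catalyst control and the neighbouring methyl centre anti to it from the (E)-boronate, after which the γ-hydroxy ester lactonises under acid catalysis.

**Step 2**
Reactants: 4 (5R)-5-[(2S)-but-3-en-2-yl]oxolan-2-one
Product: 6 (5R)-5-[(2S)-but-3-en-2-yl]-2,2-dimethoxyoxolane, via lactonium salt 5 (not isolated)
Conditions: Me3OBF4, CH2Cl2, rt; then NaOMe, MeOH, −78 → 0 °C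
Reagents that add atoms: trimethyloxonium tetrafluoroborate C[O+](C)C.F[B-](F)(F)F; sodium methoxide [Na+].[O-]C
Why: O-methylation of the lactone carbonyl gives the dialkoxycarbenium ion 5, which methoxide captures at carbon (standard lactone-to-orthoester conversion) without touching either stereocentre.

**Step 3**
Reactants: 6 (5R)-5-[(2S)-but-3-en-2-yl]-2,2-dimethoxyoxolane; 7 (2Z)-3-methylpent-2-en-4-yn-1-ol
Product: 10 (3R,5R)-5-[(2S)-but-3-en-2-yl]-3-[(3R)-3-methylpent-1-en-4-yn-3-yl]oxolan-2-one, via mixed orthoester 8 (not isolated), via ketene acetal 9 (not isolated)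
Conditions: 7 (1.5 equiv), EtCO2H (5 mol %), xylenes, 140 °C, MeOH distilled off
Reagents that add atoms: none
Why: Johnson–Claisen rearrangement, in which alcohol exchange and loss of methanol give the cyclic allyl ketene acetal 9, whose [3,3]-shift through a chair transition state should bond C5 on the ring face anti to the C7 substituent and, with methyl pseudo-equatorial and the slim ethynyl group pseudo-axial as the Z-alkene dictates, set the quaternary centre C1.

**Step 4**
Reactants: 10 (3R,5R)-5-[(2S)-but-3-en-2-yl]-3-[(3R)-3-methylpent-1-en-4-yn-3-yl]oxolan-2-one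
Product: 11 (3R)-3-[(3R,5R)-5-[(2S)-but-3-en-2-yl]-2-oxooxolan-3-yl]-3-methylpent-4-enal
Conditions: RuCl(C5H5)(Ph2PCH2PPh2) (5 mol %), iPrOH/H2O (3:1), 100 °C
Reagents that add atoms: water O
Why: Ruthenium-catalysed anti-Markovnikov hydration of the terminal alkyne through a vinylidene complex should give the aldehyde, a pathway that is closed to the two alkenes and the lactone.

**Step 5**
Reactants: 11 (3R)-3-[(3R,5R)-5-[(2S)-but-3-en-2-yl]-2-oxooxolan-3-yl]-3-methylpent-4-enal
Product: 12 (3R,5R)-5-[(2S)-but-3-en-2-yl]-3-[(3R)-5-hydroxy-3-methylpent-1-en-3-yl]oxolan-2-one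
Conditions: NaBH4, MeOH, 0 °C; AcOH quench
Reagents that add atoms: none
Why: Chemoselective borohydride reduction of the aldehyde in the presence of the less electrophilic lactone should give the primary alcohol.

**Step 6**
Reactants: 12 (3R,5R)-5-[(2S)-but-3-en-2-yl]-3-[(3R)-5-hydroxy-3-methylpent-1-en-3-yl]oxolan-2-one
Product: 13 (3R,5R)-5-[(2S)-but-3-en-2-yl]-3-[(3R)-5-iodo-3-methylpent-1-en-3-yl]oxolan-2-one
Conditions: I2, PPh3, imidazole, CH2Cl2, 0 °C → rt
Reagents that add atoms: iodine II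
Why: Appel-type iodination should convert the unhindered primary alcohol into the iodide by SN2 displacement of the oxyphosphonium group.

**Step 7**
Reactants: 13 (3R,5R)-5-[(2S)-but-3-en-2-yl]-3-[(3R)-5-iodo-3-methylpent-1-en-3-yl]oxolan-2-one
Product: 16 (2R,3R)-3-ethenyl-2-[(2R,3S)-2-hydroxy-3-methylpent-4-en-1-yl]-3-methylcyclopentan-1-one, via alkylsamarium 14 (not isolated), via samarium hemiketalate 15 (not isolated)
Conditions: SmI2 (2.5 equiv), Fe(PhCOCHCOPh)3 (2 mol %), THF, −30 °C → rt; then sat. aq. NH4Cl, 0 °C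
Reagents that add atoms: none
Why: Two single-electron transfers from divalent samarium turn the primary C–I bond into the alkylsamarium 14, which adds to the lactone carbonyl to give the bicyclic hemiketalate 15; aqueous work-up collapses 15, opening the lactone and freeing the C7 hydroxyl. The closest known reaction type is the SmI2-promoted intramolecular Barbier-type nucleophilic acyl substitution of iodoalkyl esters and lactones. The carbocycle closes in the 5-exo-trig mode (C3 onto C4), helped by the quaternary C1 in the tether. No new stereocentre is formed: C1 and C5 come unchanged from the Claisen step, and C5, now α to a ketone, is shielded from epimerisation because the carbonyl stays masked in 15 until the neutral quench. The step needs reduction of the C–I bond ahead of lactone and alkenes and a single addition only; the first follows from the large difference in reduction potential, the second from the persistence of the tetrahedral intermediate, whose tethered alkoxide does not leave while reagent is present.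

**Step 8**
Reactants: 16 (2R,3R)-3-ethenyl-2-[(2R,3S)-2-hydroxy-3-methylpent-4-en-1-yl]-3-methylcyclopentan-1-one
Product: 17 (2R,3R)-3-ethenyl-3-methyl-2-[(2R,3S)-3-methyl-2-(triethylsilyloxy)pent-4-en-1-yl]cyclopentan-1-one
Conditions: Et3SiCl, imidazole, DMF, 0 °C
Reagents that add atoms: chlorotriethylsilane CC[Si](Cl)(CC)CC
Why: Silylation masks the liberated secondary hydroxyl as a non-chelating silyl ether so that the following carbonyl addition is governed by sterics alone.

**Step 9**
Reactants: 17 (2R,3R)-3-ethenyl-3-methyl-2-[(2R,3S)-3-methyl-2-(triethylsilyloxy)pent-4-en-1-yl]cyclopentan-1-one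
Product: 19 (1R,2R,3R)-3-ethenyl-2-[(2R,3S)-2-hydroxy-3-methylpent-4-en-1-yl]-3-methyl-1-(propan-2-yl)cyclopentan-1-ol, via silyl ether carbinol 18 (not isolated)
Conditions: iPrLi (3 equiv), CeCl3 (3 equiv), THF, −78 °C; then PPTS, MeOH, rt
Reagents that add atoms: isopropyllithium [Li]C(C)C
Why: 1,2-Addition of the weakly basic organocerium reagent (enolisation suppressed) should occur on the cyclopentanone face anti to both the C5 side chain and the cis-disposed C1 methyl group, setting C4 with its hydroxyl cis to these groups, and acidic methanolysis then removes the silyl ether.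

**Step 10**
Reactants: 19 (1R,2R,3R)-3-ethenyl-2-[(2R,3S)-2-hydroxy-3-methylpent-4-en-1-yl]-3-methyl-1-(propan-2-yl)cyclopentan-1-ol
Product: 20 (1R,3aR,6S,7R,8aR)-3a,6-dimethyl-1-(propan-2-yl)-1,2,3,3a,6,7,8,8a-octahydroazulene-1,7-diol
Conditions: second-generation Grubbs catalyst RuCl2(=CHPh)(PCy3)(H2IMes) (5 mol %), CH2Cl2 (2 mM), 40 °C
Reagents that add atoms: none
Why: Ring-closing metathesis of the two monosubstituted alkenes, carried on trans-disposed arms of the cyclopentane, should close the trans-fused seven-membered ring with loss of ethene.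

**Step 11**
Reactants: 20 (1R,3aR,6S,7R,8aR)-3a,6-dimethyl-1-(propan-2-yl)-1,2,3,3a,6,7,8,8a-octahydroazulene-1,7-diol
Product: 22 (3R,3aR,8aR)-3-hydroxy-6,8a-dimethyl-3-(propan-2-yl)-2,3,3a,4,8,8a-hexahydroazulen-5(1H)-one, via deconjugated enone 21 (not isolated)
Conditions: Dess–Martin periodinane, NaHCO3, CH2Cl2, 0 °C → rt; then DBU, CH2Cl2, rt
Reagents that add atoms: none
Why: Dess–Martin oxidation of the secondary alcohol (the tertiary C4 hydroxyl is inert) gives the β,γ-unsaturated ketone 21, which DBU should isomerise through its dienolate to the conjugated trisubstituted enone, erasing the controller centres C7 and C8.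

**Step 12**
Reactants: 22 (3R,3aR,8aR)-3-hydroxy-6,8a-dimethyl-3-(propan-2-yl)-2,3,3a,4,8,8a-hexahydroazulen-5(1H)-one
Product: 24 (3R,3aS,4R,8aR)-3,4-dihydroxy-6,8a-dimethyl-3-(propan-2-yl)-2,3,3a,4,8,8a-hexahydroazulen-5(1H)-one, via lithium enolate 23 (not isolated)
Conditions: LiN(iPr)2 (2.3 equiv), THF, −78 °C; then 2-(phenylsulfonyl)-3-phenyloxaziridine, −78 °C; NH4Cl
Reagents that add atoms: 2-(phenylsulfonyl)-3-phenyloxaziridine O=S(=O)(c1ccccc1)N1OC1c1ccccc1
Why: Kinetic α′-deprotonation gives the cross-conjugated enolate 23 (one equivalent of base is consumed by the C4 hydroxyl), and electrophilic enolate hydroxylation by the N-sulfonyloxaziridine should occur on the face of C6 anti to the adjacent C5–C4 bond, setting the C6 hydroxyl trans to it.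

**Step 13**
Reactants: 24 (3R,3aS,4R,8aR)-3,4-dihydroxy-6,8a-dimethyl-3-(propan-2-yl)-2,3,3a,4,8,8a-hexahydroazulen-5(1H)-one; 25 4-(benzyloxy)benzoyl chloride
Product: 26 (3R,3aS,4R,8aR)-3-hydroxy-6,8a-dimethyl-5-oxo-3-(propan-2-yl)-1,2,3,3a,4,5,8,8a-octahydroazulen-4-yl 4-(benzyloxy)benzoate
Conditions: Et3N, DMAP (10 mol %), CH2Cl2, 0 °C → rt
Reagents that add atoms: none
Why: DMAP-catalysed acylation should esterify the secondary α′-hydroxyl selectively, the tertiary C4 hydroxyl being too hindered to react.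

**Step 14**
Reactants: 26 (3R,3aS,4R,8aR)-3-hydroxy-6,8a-dimethyl-5-oxo-3-(propan-2-yl)-1,2,3,3a,4,5,8,8a-octahydroazulen-4-yl 4-(benzyloxy)benzoate
Product: 27 (3R,3aS,4R,6S,7S,8aR)-3,6,7-trihydroxy-6,8a-dimethyl-5-oxo-3-(propan-2-yl)decahydroazulen-4-yl 4-(benzyloxy)benzoate
Conditions: OsO4 (5 mol %), N-methylmorpholine N-oxide (1.5 equiv), citric acid, acetone/H2O (4:1), rt
Reagents that add atoms: N-methylmorpholine N-oxide C[N+]1([O-])CCOCC1; water O
Why: Catalytic osmium tetroxide syn-dihydroxylation of the enone alkene should take place on the face anti to the axial C1 methyl group, which screens the other face at C9, giving the cis-8,9-diol on the side of the C6 ester.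

**Step 15**
Reactants: 27 (3R,3aS,4R,6S,7S,8aR)-3,6,7-trihydroxy-6,8a-dimethyl-5-oxo-3-(propan-2-yl)decahydroazulen-4-yl 4-(benzyloxy)benzoate
Product: 28 (3R,3aS,4R,6S,7S,8aR)-3,6,7-trihydroxy-6,8a-dimethyl-5-oxo-3-(propan-2-yl)decahydroazulen-4-yl 4-hydroxybenzoate
Conditions: H2 (1 atm), palladium on carbon (Pd/C, 10 wt %), EtOAc, rt
Reagents that add atoms: none
Why: Hydrogenolysis of the benzyl aryl ether should free the phenol; no alkene remains, and ketone, aryl ester and alcohols are inert under these conditions.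

**Compound list**

1 | methyl 4-oxobutanoate | COC(=O)CCC=O | starting material
2 | (E)-crotylboronic acid pinacol ester | C/C=C/CB1OC(C)(C)C(C)(C)O1 | starting material
3 | methyl (4R,5S)-4-hydroxy-5-methylhept-6-enoate | C=C[C@H](C)[C@H](O)CCC(=O)OC | intermediate
4 | (5R)-5-[(2S)-but-3-en-2-yl]oxolan-2-one | C=C[C@H](C)[C@H]1CCC(=O)O1 | intermediate
5 | (5R)-5-[(2S)-but-3-en-2-yl]-2-methoxy-4,5-dihydro-3H-furan-1-ium tetrafluoroborate | C=C[C@H](C)[C@H]1CCC(OC)=[O+]1.F[B-](F)(F)F | intermediate
6 | (5R)-5-[(2S)-but-3-en-2-yl]-2,2-dimethoxyoxolane | C=C[C@H](C)[C@H]1CCC(OC)(OC)O1 | intermediate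
7 | (2Z)-3-methylpent-2-en-4-yn-1-ol | OC/C=C(/C)C#C | starting material
8 | (5R)-5-[(2S)-but-3-en-2-yl]-2-methoxy-2-{[(2Z)-3-methylpent-2-en-4-yn-1-yl]oxy}oxolane (both C2 epimers) | C=C[C@H](C)[C@H]1CCC(OC)(OC/C=C(/C)C#C)O1 | intermediate
9 | (2R)-2-[(2S)-but-3-en-2-yl]-5-{[(2Z)-3-methylpent-2-en-4-yn-1-yl]oxy}-2,3-dihydrofuran | C=C[C@H](C)[C@H]1CC=C(OC/C=C(/C)C#C)O1 | intermediate
10 | (3R,5R)-5-[(2S)-but-3-en-2-yl]-3-[(3R)-3-methylpent-1-en-4-yn-3-yl]oxolan-2-one | C=C[C@H](C)[C@H]1C[C@@H](C(=O)O1)[C@](C)(C#C)C=C | intermediate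
11 | (3R)-3-[(3R,5R)-5-[(2S)-but-3-en-2-yl]-2-oxooxolan-3-yl]-3-methylpent-4-enal | C=C[C@H](C)[C@H]1C[C@@H](C(=O)O1)[C@](C)(CC=O)C=C | intermediate
12 | (3R,5R)-5-[(2S)-but-3-en-2-yl]-3-[(3R)-5-hydroxy-3-methylpent-1-en-3-yl]oxolan-2-one | C=C[C@H](C)[C@H]1C[C@@H](C(=O)O1)[C@](C)(CCO)C=C | intermediate
13 | (3R,5R)-5-[(2S)-but-3-en-2-yl]-3-[(3R)-5-iodo-3-methylpent-1-en-3-yl]oxolan-2-one | C=C[C@H](C)[C@H]1C[C@@H](C(=O)O1)[C@](C)(CCI)C=C | intermediate
14 | alkylsamarium diiodide from 13 (SmI2 on C3 in place of iodine) | C=C[C@H](C)[C@H]1C[C@@H](C(=O)O1)[C@](C)(CC[Sm](I)I)C=C | intermediate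
15 | diiodosamarium alkoxide of the bicyclic hemiketal (2-oxabicyclo[3.3.0]octane; C4 bound to C3, C5, ring O and O–Sm) | C=C[C@H](C)[C@H]1C[C@H]2C(O[Sm](I)I)(O1)CC[C@]2(C)C=C | intermediate
16 | (2R,3R)-3-ethenyl-2-[(2R,3S)-2-hydroxy-3-methylpent-4-en-1-yl]-3-methylcyclopentan-1-one | C=C[C@H](C)[C@H](O)C[C@H]1C(=O)CC[C@]1(C)C=C | intermediate
17 | (2R,3R)-3-ethenyl-3-methyl-2-[(2R,3S)-3-methyl-2-(triethylsilyloxy)pent-4-en-1-yl]cyclopentan-1-one | C=C[C@H](C)[C@H](O[Si](CC)(CC)CC)C[C@H]1C(=O)CC[C@]1(C)C=C | intermediate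
18 | (1R,2R,3R)-3-ethenyl-3-methyl-2-[(2R,3S)-3-methyl-2-(triethylsilyloxy)pent-4-en-1-yl]-1-(propan-2-yl)cyclopentan-1-ol | C=C[C@H](C)[C@H](O[Si](CC)(CC)CC)C[C@H]1[C@](O)(C(C)C)CC[C@]1(C)C=C | intermediate
19 | (1R,2R,3R)-3-ethenyl-2-[(2R,3S)-2-hydroxy-3-methylpent-4-en-1-yl]-3-methyl-1-(propan-2-yl)cyclopentan-1-ol | C=C[C@H](C)[C@H](O)C[C@H]1[C@](O)(C(C)C)CC[C@]1(C)C=C | intermediate
20 | (1R,3aR,6S,7R,8aR)-3a,6-dimethyl-1-(propan-2-yl)-1,2,3,3a,6,7,8,8a-octahydroazulene-1,7-diol | CC(C)[C@]1(O)CC[C@]2(C)C=C[C@H](C)[C@H](O)C[C@H]21 | intermediate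
21 | (3R,3aR,6S,8aR)-3-hydroxy-6,8a-dimethyl-3-(propan-2-yl)-2,3,3a,4,6,8a-hexahydroazulen-5(1H)-one | CC(C)[C@]1(O)CC[C@]2(C)C=C[C@H](C)C(=O)C[C@H]21 | intermediate
22 | (3R,3aR,8aR)-3-hydroxy-6,8a-dimethyl-3-(propan-2-yl)-2,3,3a,4,8,8a-hexahydroazulen-5(1H)-one | CC(C)[C@]1(O)CC[C@]2(C)CC=C(C)C(=O)C[C@H]21 | intermediate
23 | dilithium alkoxide-enolate of 22 (C6=C7 enolate) | CC(C)[C@]1(O[Li])CC[C@]2(C)CC=C(C)C(O[Li])=C[C@H]21 | intermediate
24 | (3R,3aS,4R,8aR)-3,4-dihydroxy-6,8a-dimethyl-3-(propan-2-yl)-2,3,3a,4,8,8a-hexahydroazulen-5(1H)-one | CC(C)[C@]1(O)CC[C@]2(C)CC=C(C)C(=O)[C@H](O)[C@H]21 | intermediate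
25 | 4-(benzyloxy)benzoyl chloride | O=C(Cl)c1ccc(OCc2ccccc2)cc1 | starting material
26 | (3R,3aS,4R,8aR)-3-hydroxy-6,8a-dimethyl-5-oxo-3-(propan-2-yl)-1,2,3,3a,4,5,8,8a-octahydroazulen-4-yl 4-(benzyloxy)benzoate | CC(C)[C@]1(O)CC[C@]2(C)CC=C(C)C(=O)[C@H](OC(=O)c3ccc(OCc4ccccc4)cc3)[C@H]21 | intermediate
27 | (3R,3aS,4R,6S,7S,8aR)-3,6,7-trihydroxy-6,8a-dimethyl-5-oxo-3-(propan-2-yl)decahydroazulen-4-yl 4-(benzyloxy)benzoate | CC(C)[C@]1(O)CC[C@]2(C)C[C@H](O)[C@](C)(O)C(=O)[C@H](OC(=O)c3ccc(OCc4ccccc4)cc3)[C@H]21 | intermediate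
28 | (3R,3aS,4R,6S,7S,8aR)-3,6,7-trihydroxy-6,8a-dimethyl-5-oxo-3-(propan-2-yl)decahydroazulen-4-yl 4-hydroxybenzoate | CC(C)[C@]1(O)CC[C@]2(C)C[C@H](O)[C@](C)(O)C(=O)[C@H](OC(=O)c3ccc(O)cc3)[C@H]21 | target

**Step count and weak points**

Total step count: 15. Longest linear sequence: 15 steps (from 1).

Steps most likely to fail:

Step 3. The cyclic ketene acetal may rearrange with poor face selectivity or partly through a boat transition state, or the orthoester may open under the acid before it rearranges; each erodes the C5/C1 configuration. The fallback moves the rearrangement to the open-chain ester enolate (Ireland–Claisen), where enolate geometry is set by the base and solvent. It sets out from 4. Saponification (LiOH, THF/H2O), silylation (tBuMe2SiCl, imidazole) and cleavage of the silyl ester (K2CO3, MeOH) should give (4R,5S)-4-[(tert-butyldimethylsilyl)oxy]-5-methylhept-6-enoic acid F1. Esterification with 7 (EDC, DMAP) should give (2Z)-3-methylpent-2-en-4-yn-1-yl (4R,5S)-4-[(tert-butyldimethylsilyl)oxy]-5-methylhept-6-enoate F2. Treatment with LiN(iPr)2 (2.3 equiv) and Me3SiCl in THF/DMPU at −78 °C, where the enolate with the chain cis to the O-metal bond is favoured (the geometry the lactone ring had enforced), then warming to 60 °C and K2CO3/MeOH, should give (2R,4R,5S)-4-[(tert-butyldimethylsilyl)oxy]-5-methyl-2-[(3R)-3-methylpent-1-en-4-yn-3-yl]hept-6-enoic acid F3, together with its isomer epimeric at both new centres. TsOH in MeOH removes the silyl group and closes the lactone; the two lactones are separated, and the route is rejoined at 10.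

Step 7. The alkylsamarium may be protonated before it cyclises (simple loss of iodine), or the lactone may be reduced at the carbonyl, or addition to the hindered carbonyl may be slow. The fallback forms the same bond by olefination instead of electron transfer. It sets out from 13. Heating with PPh3 in MeCN should give {(3R)-3-[(3R,5R)-5-[(2S)-but-3-en-2-yl]-2-oxooxolan-3-yl]-3-methylpent-4-en-1-yl}triphenylphosphonium iodide F4. Deprotonation with KN(SiMe3)2 in toluene (0 → 80 °C) should bring about an intramolecular Wittig reaction of the ylide with the lactone carbonyl, giving the bicyclic enol ether 2-[(2S)-but-3-en-2-yl]-4-ethenyl-4-methyl-3,3a,4,5-tetrahydro-2H-cyclopenta[b]furan F5 (configurations as in 13). Brief treatment with 0.1 M HCl in THF hydrolyses the enol ether to the hydroxy ketone, and the route is rejoined at 16.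

Step 14. Osmylation may occur on the wrong face of the enone, or be slow on the electron-poor alkene so that the ester migrates or is lost. The fallback uses hydrogen-bond direction by the free C6 hydroxyl and acylates afterwards. It sets out from 24. OsO4 (1 equiv) with TMEDA in CH2Cl2 at −78 °C, then aqueous NaHSO3, should add syn to the C6 hydroxyl and give (3R,3aS,4R,6S,7S,8aR)-3,4,6,7-tetrahydroxy-6,8a-dimethyl-3-(propan-2-yl)octahydroazulen-5(1H)-one F6. 2,2-Dimethoxypropane and PPTS should protect the cis-8,9-diol as the acetonide F7. Acylation with 25 (Et3N, DMAP) should give the acetonide ester F8. Aqueous acetic acid (80 %, 40 °C) removes the acetonide, and the route is rejoined at 27.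

**Further compounds**

F1 | step 3 | (4R,5S)-4-[(tert-butyldimethylsilyl)oxy]-5-methylhept-6-enoic acid | C=C[C@H](C)[C@H](O[Si](C)(C)C(C)(C)C)CCC(=O)O
F2 | step 3 | (2Z)-3-methylpent-2-en-4-yn-1-yl (4R,5S)-4-[(tert-butyldimethylsilyl)oxy]-5-methylhept-6-enoate | C=C[C@H](C)[C@H](O[Si](C)(C)C(C)(C)C)CCC(=O)OC/C=C(/C)C#C
F3 | step 3 | (2R,4R,5S)-4-[(tert-butyldimethylsilyl)oxy]-5-methyl-2-[(3R)-3-methylpent-1-en-4-yn-3-yl]hept-6-enoic acid | C=C[C@H](C)[C@H](O[Si](C)(C)C(C)(C)C)C[C@@H](C(=O)O)[C@](C)(C#C)C=C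
F4 | step 7 | {(3R)-3-[(3R,5R)-5-[(2S)-but-3-en-2-yl]-2-oxooxolan-3-yl]-3-methylpent-4-en-1-yl}triphenylphosphonium iodide | C=C[C@H](C)[C@H]1C[C@@H](C(=O)O1)[C@](C)(CC[P+](c1ccccc1)(c1ccccc1)c1ccccc1)C=C.[I-]
F5 | step 7 | 2-[(2S)-but-3-en-2-yl]-4-ethenyl-4-methyl-3,3a,4,5-tetrahydro-2H-cyclopenta[b]furan (configurations as in 13) | C=C[C@H](C)[C@H]1C[C@H]2C(=CC[C@]2(C)C=C)O1
F6 | step 14 | (3R,3aS,4R,6S,7S,8aR)-3,4,6,7-tetrahydroxy-6,8a-dimethyl-3-(propan-2-yl)octahydroazulen-5(1H)-one | CC(C)[C@]1(O)CC[C@]2(C)C[C@H](O)[C@](C)(O)C(=O)[C@H](O)[C@H]21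
F7 | step 14 | 8,9-O-isopropylidene acetal (acetonide) of F6 | CC(C)[C@]1(O)CC[C@]2(C)C[C@@H]3OC(C)(C)O[C@]3(C)C(=O)[C@H](O)[C@H]21
F8 | step 14 | 6-O-[4-(benzyloxy)benzoyl] ester of acetonide F7 | CC(C)[C@]1(O)CC[C@]2(C)C[C@@H]3OC(C)(C)O[C@]3(C)C(=O)[C@H](OC(=O)c4ccc(OCc5ccccc5)cc4)[C@H]21
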